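A direct plan would condense a selectively protected phloroacetophenone with a protected protocatechualdehyde to chalcone A1. It would turn A1 into the isoflavone by an oxidative 1,2-aryl shift with a trivalent iodine reagent and acid-mediated closure of ring C, and debenzylate to diphenol A2. Both prenyl groups would come from the bis(1,1-dimethylallyl) ether A3 by double Claisen rearrangement.
Its weakest steps would be: (a) the four selective mono-protections at the start, which would build no skeleton and rest on small differences between nearly equivalent phenols; (b) the oxidative aryl shift with ring closure, which would expose two acid-labile MOM ethers and a very electron-rich ring A to oxidant and sulfonic acid; (c) the etherification of the chelated 5-OH and the double Claisen rearrangement, three steps on the most advanced material to place two C5 groups, with para or abnormal rearrangement and chromene or chroman formation as by-paths.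

**Plan of the new route**
- The retrosynthesis cuts ring A itself: C8–C8a, C5–C6, C7–C8 and C4a–C5 would form in one flask from pyranonyl diazomethyl ketone 14 and the prenyl-bearing silyl ynol ether 18.
- Before that it cuts C3–C1′ (Suzuki coupling of triflate 10 with boronate 7) and, in ring B, C1′–B and C5′–prenyl (C–H borylation, directed ortho-metalation).
- Ring order: ring C is bought as comenic acid, ring B is attached to it, ring A is built last.
- Enabling feature: ring A is a 2-alkylresorcinol, C5(OH)–C6(prenyl)–C7(OH)–C8(H), fused through C4a=C8a to a 4-pyranone. These atoms map one by one onto a ketene C=O, the C≡C–O of an ynol ether, a ketene CH and the C2=C3 bond of a pyranone with free C3–H.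
- Ring A appears with 5-OH free and prenyl locked at C6, so no phenols need telling apart, no aryl group migrates, and no O-allylation or Claisen rearrangement occurs.

Key step: step 10

Remark: comenic acid and methyl 4-methylpent-3-enoate are treated as purchased. Ar stands for 3,4-bis(methoxymethoxy)-5-(3-methylbut-2-en-1-yl)phenyl and prenyl for 3-methylbut-2-en-1-yl.

**Step 1**
Reactants: 1 catechol (benzene-1,2-diol)
Product: 2 1,2-bis(methoxymethoxy)benzene
Conditions: MOMCl (2.5 equiv), i-Pr2NEt (3 equiv), CH2Cl2, 0 °C → rt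
Reagents that add atoms: chloromethyl methyl ether, COCCl
Why: Double O-alkylation of the phenols with an α-chloro ether under amine base (acetal-type Williamson etherification); both oxygens are protected alike, so no selectivity is asked for.

**Step 2**
Reactants: 2 1,2-bis(methoxymethoxy)benzene; 3 1-bromo-3-methylbut-2-ene (prenyl bromide)
Product: 6 1,2-bis(methoxymethoxy)-3-(3-methylbut-2-en-1-yl)benzene, via aryllithium 4 (not isolated), via arylcopper 5 (not isolated)
Conditions: n-BuLi (1.1 equiv), TMEDA, THF, 0 °C; CuBr·SMe2 (1.0 equiv), −78 °C; 3, −78 °C → rt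
Reagents that add atoms: none
Why: Directed ortho-metalation, in which the OMOM groups guide n-BuLi to the one kind of ortho C–H (C3 and C6 are equivalent), followed by Li-to-Cu exchange and allylic substitution at the unhindered CH2 end of prenyl bromide, which should place an intact prenyl group next to one oxygen.

**Step 3**
Reactants: 6 1,2-bis(methoxymethoxy)-3-(3-methylbut-2-en-1-yl)benzene
Product: 7 2-[3,4-bis(methoxymethoxy)-5-(3-methylbut-2-en-1-yl)phenyl]-4,4,5,5-tetramethyl-1,3,2-dioxaborolane (Ar–Bpin)
Conditions: B2pin2 (1.0 equiv), [Ir(OMe)(cod)]2 (1.5 mol%), 4,4′-di-tert-butyl-2,2′-bipyridine (3 mol%), THF, 60 °C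
Reagents that add atoms: bis(pinacolato)diboron, CC1(C)OB(B2OC(C)(C)C(C)(C)O2)OC1(C)C
Why: Sterically controlled iridium-catalysed aromatic C–H borylation; in this 1,2,3-trisubstituted benzene only C5–H has no ortho neighbour, so boron should enter para to the oxygen that is flanked by the prenyl group (the future C1′), and the trisubstituted alkene should be too hindered to react.

**Step 4**
Reactants: 8 comenic acid (5-hydroxy-4-oxo-4H-pyran-2-carboxylic acid)
Product: 9 methyl 5-hydroxy-4-oxo-4H-pyran-2-carboxylate
Conditions: MeOH, H2SO4 (cat.), reflux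
Reagents that add atoms: methanol, CO
Why: Fischer esterification, which leaves the enolic 5-OH and the pyranone untouched and masks the acid for the triflation and coupling.

**Step 5**
Reactants: 9 methyl 5-hydroxy-4-oxo-4H-pyran-2-carboxylate
Product: 10 methyl 4-oxo-5-{[(trifluoromethyl)sulfonyl]oxy}-4H-pyran-2-carboxylate
Conditions: Tf2O (1.1 equiv), pyridine, CH2Cl2, −20 → 0 °C
Reagents that add atoms: trifluoromethanesulfonic anhydride, O=S(=O)(OS(=O)(=O)C(F)(F)F)C(F)(F)F
Why: O-sulfonylation of the acidic enol-type 5-OH of a 3-hydroxy-4-pyranone, as is routine for kojic acid derivatives, which should give a triflate activated for oxidative addition.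

**Step 6**
Reactants: 10 methyl 4-oxo-5-{[(trifluoromethyl)sulfonyl]oxy}-4H-pyran-2-carboxylate; 7 Ar–Bpin
Product: 11 methyl 5-Ar-4-oxo-4H-pyran-2-carboxylate
Conditions: Pd(dppf)Cl2 (5 mol%), K3PO4 (3 equiv), 1,4-dioxane–H2O (20:1), 70 °C, Ar
Reagents that add atoms: none
Why: Suzuki–Miyaura coupling that forms the future C3–C1′ bond; zerovalent palladium should insert readily into the electron-poor C–OTf bond next to the pyranone carbonyl, the boronate has no ortho substituent, and any ester saponified here is simply the product of step 7.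

**Step 7**
Reactants: 11 methyl 5-Ar-4-oxo-4H-pyran-2-carboxylate
Product: 12 5-Ar-4-oxo-4H-pyran-2-carboxylic acid
Conditions: LiOH·H2O (1.1 equiv), THF–H2O (3:1), 0 °C; cold 0.5 M HCl to pH 4
Reagents that add atoms: lithium hydroxide, [Li+].[OH-]
Why: Saponification of an activated ester; at 0 °C with barely one equivalent of hydroxide, attack at the ester carbonyl should outrun conjugate addition to C6 of the pyranone (ring opening), and the MOM ethers are stable to base and to the brief cold acidification.

**Step 8**
Reactants: 12 5-Ar-4-oxo-4H-pyran-2-carboxylic acid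
Product: 14 5-Ar-2-(2-diazoacetyl)-4H-pyran-4-one, via mixed anhydride 13 (not isolated)
Conditions: i-BuOCOCl (1.05 equiv), N-methylmorpholine (1.1 equiv), THF, −15 °C; CH2N2 (Et2O, 3 equiv), −15 → 0 °C
Reagents that add atoms: diazomethane, C=[N+]=[N-]
Why: C-acylation of diazomethane by a mixed carbonic anhydride (first stage of an Arndt–Eistert sequence); this activation sets free no HCl, so the MOM ethers are safe, and the anhydride should react far faster than the vinylogous-ester double bonds of the pyranone.

**Step 9**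
Reactants: 15 methyl 4-methylpent-3-enoate
Product: 18 triisopropyl[(5-methylhex-4-en-1-yn-1-yl)oxy]silane, via dibromo enolate 16 (not isolated), via lithium ynolate 17 (not isolated)
Conditions: CH2Br2 (1.1 equiv), LiTMP (lithium 2,2,6,6-tetramethylpiperidide, 2.2 equiv), THF, −78 °C; n-BuLi, −78 → 20 °C; TIPSCl, −78 → 0 °C
Reagents that add atoms: dibromomethane, BrCBr; chlorotriisopropylsilane, CC(C)[Si](Cl)(C(C)C)C(C)C
Why: Kowalski ester homologation, in which LiCHBr2 adds to the ester to give dibromo enolate 16, bromine–lithium exchange and 1,2-shift of the prenyl-bearing CH2 group give ynolate 17, and the bulky silyl chloride should silylate 17 on oxygen and not on carbon.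

**Step 10**
Reactants: 14 5-Ar-2-(2-diazoacetyl)-4H-pyran-4-one; 18 triisopropyl[(5-methylhex-4-en-1-yn-1-yl)oxy]silane
Product: 24 3-Ar-5,7-dihydroxy-6-(3-methylbut-2-en-1-yl)-4H-chromen-4-one, via ketene 19 (not isolated), via cyclobutenone 20 (not isolated), via dienylketene 21 (not isolated), via cyclohexadienone 22 (not isolated), via silyl ether 23 (not isolated)
Conditions: 18 (2 equiv), hν (365 nm LED, Pyrex), ClCH2CH2Cl, 20 °C, Ar; then 80 °C (dark); then TBAF–AcOH (1:1, 1.5 equiv), THF, 0 °C
Reagents that add atoms: none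
Why: Light expels N2 from 14 and the pyranonyl group shifts to the carbene carbon (Wolff rearrangement) to give ketene 19, which adds to the polarised ynol ether 18 in a [2+2] cycloaddition (ketene carbonyl carbon to the nucleophilic, prenyl-bearing alkyne carbon) to give cyclobutenone 20; at 80 °C 20 opens in a conrotatory four-electron ring opening to dienylketene 21, which closes onto C3 of the pyranone and enolises (22 to 23), and fluoride then removes the silyl group. The closest known reaction type is the Danheiser benzannulation in its diazo ketone form, which builds resorcinol rings on alkenyl, aryl and heteroaryl diazomethyl ketones with siloxyalkynes and is related to the Smith–Hoehn naphthol synthesis. Ring A is closed by a thermal disrotatory six-electron electrocyclisation that forms C4a–C5 (the four-membered ring before it arises by [2+2] and is opened again), and tautomerisation makes it aromatic. No stereocentre remains, since the one in 20 and the one in 22 are lost on ring opening and enolisation. The step needs one orientation of the [2+2], which the ynol ether secures because its oxygen-bearing carbon bonds to the ketene CH, so that the prenyl group ends at C6 between the two oxygens and H at C8, and it needs closure at one site, which is secured because C3–H is the only pyranone position within reach of the ketene carbon. Light of 365 nm should be absorbed by the diazo ketone and hardly by the aryl-pyranone, the excess of 18 should intercept 19 before it dimerises, and the new 5-OH is hydrogen-bonded to C4=O and so should not be acylated by ketene.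

**Step 11**
Reactants: 24 3-Ar-5,7-dihydroxy-6-(3-methylbut-2-en-1-yl)-4H-chromen-4-one
Product: 25 isoangustone A
Conditions: 3 M HCl (aq)–MeOH (1:4), rt → 40 °C, Ar
Reagents that add atoms: none
Why: Acid-catalysed acetal exchange of the two aryl MOM ethers with methanol; dilute acid at or below 40 °C under argon should leave the prenyl double bonds unprotonated (no chroman) and the catechol unoxidised.

**Compound list**
1 | catechol | Oc1ccccc1O | starting material
2 | 1,2-bis(methoxymethoxy)benzene | COCOc1ccccc1OCOC | intermediate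
3 | 1-bromo-3-methylbut-2-ene (prenyl bromide) | CC(C)=CCBr | starting material
4 | [2,3-bis(methoxymethoxy)phenyl]lithium | [Li]c1cccc(OCOC)c1OCOC | intermediate (not isolated)
5 | [2,3-bis(methoxymethoxy)phenyl]copper | [Cu]c1cccc(OCOC)c1OCOC | intermediate (not isolated)
6 | 1,2-bis(methoxymethoxy)-3-(3-methylbut-2-en-1-yl)benzene | COCOc1cccc(CC=C(C)C)c1OCOC | intermediate
7 | 2-[3,4-bis(methoxymethoxy)-5-(3-methylbut-2-en-1-yl)phenyl]-4,4,5,5-tetramethyl-1,3,2-dioxaborolane | COCOc1cc(B2OC(C)(C)C(C)(C)O2)cc(CC=C(C)C)c1OCOC | intermediate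
8 | comenic acid (5-hydroxy-4-oxo-4H-pyran-2-carboxylic acid) | O=C(O)c1cc(=O)c(O)co1 | starting material
9 | methyl 5-hydroxy-4-oxo-4H-pyran-2-carboxylate | COC(=O)c1cc(=O)c(O)co1 | intermediate
10 | methyl 4-oxo-5-{[(trifluoromethyl)sulfonyl]oxy}-4H-pyran-2-carboxylate | COC(=O)c1cc(=O)c(OS(=O)(=O)C(F)(F)F)co1 | intermediate
11 | methyl 5-[3,4-bis(methoxymethoxy)-5-(3-methylbut-2-en-1-yl)phenyl]-4-oxo-4H-pyran-2-carboxylate | COC(=O)c1cc(=O)c(-c2cc(OCOC)c(OCOC)c(CC=C(C)C)c2)co1 | intermediate
12 | 5-[3,4-bis(methoxymethoxy)-5-(3-methylbut-2-en-1-yl)phenyl]-4-oxo-4H-pyran-2-carboxylic acid | O=C(O)c1cc(=O)c(-c2cc(OCOC)c(OCOC)c(CC=C(C)C)c2)co1 | intermediate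
13 | isobutyl carbonic anhydride of acid 12 | CC(C)COC(=O)OC(=O)c1cc(=O)c(-c2cc(OCOC)c(OCOC)c(CC=C(C)C)c2)co1 | intermediate (not isolated)
14 | 5-[3,4-bis(methoxymethoxy)-5-(3-methylbut-2-en-1-yl)phenyl]-2-(2-diazoacetyl)-4H-pyran-4-one | [N-]=[N+]=CC(=O)c1cc(=O)c(-c2cc(OCOC)c(OCOC)c(CC=C(C)C)c2)co1 | intermediate
15 | methyl 4-methylpent-3-enoate | COC(=O)CC=C(C)C | starting material
16 | lithium 1,1-dibromo-5-methylhexa-1,4-dien-2-olate | [Li+].[O-]C(CC=C(C)C)=C(Br)Br | intermediate (not isolated)
17 | lithium 5-methylhex-4-en-1-yn-1-olate | [Li+].[O-]C#CCC=C(C)C | intermediate (not isolated)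
18 | triisopropyl[(5-methylhex-4-en-1-yn-1-yl)oxy]silane | CC(C)=CCC#CO[Si](C(C)C)(C(C)C)C(C)C | intermediate
19 | 2-(5-Ar-4-oxo-4H-pyran-2-yl)ethen-1-one (pyranonylketene) | O=C=Cc1cc(=O)c(-c2cc(OCOC)c(OCOC)c(CC=C(C)C)c2)co1 | intermediate (not isolated)
20 | 4-(5-Ar-4-oxo-4H-pyran-2-yl)-2-(3-methylbut-2-en-1-yl)-3-[(triisopropylsilyl)oxy]cyclobut-2-en-1-one (racemic) | O=C1C(CC=C(C)C)=C(O[Si](C(C)C)(C(C)C)C(C)C)C1c1cc(=O)c(-c2cc(OCOC)c(OCOC)c(CC=C(C)C)c2)co1 | intermediate (not isolated)
21 | (3E)-4-(5-Ar-4-oxo-4H-pyran-2-yl)-2-(3-methylbut-2-en-1-yl)-3-[(triisopropylsilyl)oxy]buta-1,3-dien-1-one (pyranone cis to the ketene carbon) | O=C=C(CC=C(C)C)/C(O[Si](C(C)C)(C(C)C)C(C)C)=C\c1cc(=O)c(-c2cc(OCOC)c(OCOC)c(CC=C(C)C)c2)co1 | intermediate (not isolated)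
22 | 3-Ar-6-(3-methylbut-2-en-1-yl)-7-[(triisopropylsilyl)oxy]-4aH-chromene-4,5-dione (racemic) | O=C1C(CC=C(C)C)=C(O[Si](C(C)C)(C(C)C)C(C)C)C=C2OC=C(c3cc(OCOC)c(OCOC)c(CC=C(C)C)c3)C(=O)C12 | intermediate (not isolated)
23 | 3-Ar-5-hydroxy-6-(3-methylbut-2-en-1-yl)-7-[(triisopropylsilyl)oxy]-4H-chromen-4-one | CC(C)=CCc1c(O[Si](C(C)C)(C(C)C)C(C)C)cc2occ(-c3cc(OCOC)c(OCOC)c(CC=C(C)C)c3)c(=O)c2c1O | intermediate (not isolated)
24 | 3-[3,4-bis(methoxymethoxy)-5-(3-methylbut-2-en-1-yl)phenyl]-5,7-dihydroxy-6-(3-methylbut-2-en-1-yl)-4H-chromen-4-one | CC(C)=CCc1c(O)cc2occ(-c3cc(OCOC)c(OCOC)c(CC=C(C)C)c3)c(=O)c2c1O | intermediate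
25 | isoangustone A [3-[3,4-dihydroxy-5-(3-methylbut-2-en-1-yl)phenyl]-5,7-dihydroxy-6-(3-methylbut-2-en-1-yl)-4H-chromen-4-one] | CC(C)=CCc1cc(-c2coc3cc(O)c(CC=C(C)C)c(O)c3c2=O)cc(O)c1O | target

**Count and risks**
Total steps: 11. Longest linear sequence: 8 steps (steps 1, 2, 3, 6, 7, 8, 10, 11).

Step 10 is the most likely to fail. Light may drive side reactions of the aryl-pyranone and the prenyl double bonds (enone–alkene photocycloaddition, pyranone photoisomerisation), the ketene may dimerise before it is captured, or the sequence may stall at the cyclobutenone. The fallback generates the same ketene in the dark and sets out from diazo ketone 14. Silver-catalysed Wolff rearrangement in wet THF (PhCO2Ag, Et3N, THF–H2O) should give (5-Ar-4-oxo-4H-pyran-2-yl)acetic acid F1, which is kept cold because it is a vinylogous β-keto acid. 1-Chloro-N,N,2-trimethylprop-1-en-1-amine in CH2Cl2 at 0 °C, neutral conditions that spare the MOM ethers, should give (5-Ar-4-oxo-4H-pyran-2-yl)acetyl chloride F2. Slow addition of F2 to Et3N and 18 at 0–20 °C should form ketene 19 by dehydrochlorination and bring the route back at cyclobutenone 20, which can then be isolated and heated on its own in toluene before desilylation.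

Step 9 is second. The base may deprotonate the doubly activated α-CH2 of the β,γ-unsaturated ester (enolisation and double-bond migration) instead of adding to the carbonyl, or the ynolate may be silylated on carbon to a silylketene. The fallback sets out from prenyl bromide 3. Coupling with ethynylmagnesium bromide (CuCl cat., THF) should give 5-methylhex-4-en-1-yne F3, and n-BuLi its acetylide (5-methylhex-4-en-1-yn-1-yl)lithium F4. Oxidation of F4 with lithium tert-butyl peroxide (t-BuOOH, LiN(SiMe3)2, THF, −78 → 0 °C) should give lithium ynolate 17, where the route is rejoined and silylation follows as in step 9.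

Step 3 is third. The iridium boryl catalyst or the pinacolborane set free may engage the prenyl double bond (hydroboration, isomerisation), or some borylation may occur next to OMOM. The fallback borylates before the alkene is present and sets out from 2 through aryllithium 4. Quenching 4 with I2 should give 1-iodo-2,3-bis(methoxymethoxy)benzene F5. The same iridium-catalysed borylation of this alkene-free 1,2,3-trisubstituted arene should give 2-[3-iodo-4,5-bis(methoxymethoxy)phenyl]-4,4,5,5-tetramethyl-1,3,2-dioxaborolane F6. Iodine–magnesium exchange (i-PrMgCl·LiCl, THF, −40 °C, boronate tolerated in the cold) should give [2,3-bis(methoxymethoxy)-5-(4,4,5,5-tetramethyl-1,3,2-dioxaborolan-2-yl)phenyl]magnesium chloride F7. Allylation of F7 with 3 (Li2CuCl4 cat.) comes back at boronate 7.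

**Further compounds**
F1 | step 10 | {5-[3,4-bis(methoxymethoxy)-5-(3-methylbut-2-en-1-yl)phenyl]-4-oxo-4H-pyran-2-yl}acetic acid | O=C(O)Cc1cc(=O)c(-c2cc(OCOC)c(OCOC)c(CC=C(C)C)c2)co1
F2 | step 10 | {5-[3,4-bis(methoxymethoxy)-5-(3-methylbut-2-en-1-yl)phenyl]-4-oxo-4H-pyran-2-yl}acetyl chloride | O=C(Cl)Cc1cc(=O)c(-c2cc(OCOC)c(OCOC)c(CC=C(C)C)c2)co1
F3 | step 9 | 5-methylhex-4-en-1-yne | C#CCC=C(C)C
F4 | step 9 | (5-methylhex-4-en-1-yn-1-yl)lithium | [Li]C#CCC=C(C)C
F5 | step 3 | 1-iodo-2,3-bis(methoxymethoxy)benzene | COCOc1cccc(I)c1OCOC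
F6 | step 3 | 2-[3-iodo-4,5-bis(methoxymethoxy)phenyl]-4,4,5,5-tetramethyl-1,3,2-dioxaborolane | COCOc1cc(B2OC(C)(C)C(C)(C)O2)cc(I)c1OCOC
F7 | step 3 | [2,3-bis(methoxymethoxy)-5-(4,4,5,5-tetramethyl-1,3,2-dioxaborolan-2-yl)phenyl]magnesium chloride | COCOc1cc(B2OC(C)(C)C(C)(C)O2)cc([Mg]Cl)c1OCOC
A1 | direct plan | (E)-1-[2-(benzyloxy)-6-hydroxy-4-(methoxymethoxy)phenyl]-3-[4-(benzyloxy)-3-(methoxymethoxy)phenyl]prop-2-en-1-one | O=C(/C=C/c1ccc(OCc2ccccc2)c(OCOC)c1)c1c(O)cc(OCOC)cc1OCc1ccccc1
A2 | direct plan | 5-hydroxy-3-[4-hydroxy-3-(methoxymethoxy)phenyl]-7-(methoxymethoxy)-4H-chromen-4-one | O=c1c(-c2ccc(O)c(OCOC)c2)coc2cc(OCOC)cc(O)c12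
A3 | direct plan | 7-(methoxymethoxy)-3-[3-(methoxymethoxy)-4-[(2-methylbut-3-en-2-yl)oxy]phenyl]-5-[(2-methylbut-3-en-2-yl)oxy]-4H-chromen-4-one | O=c1c(-c2ccc(OC(C)(C)C=C)c(OCOC)c2)coc2cc(OCOC)cc(OC(C)(C)C=C)c12
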